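**Retrosynthetic overview**
- The target is a (2R,3S,4R)-flavan-3,4-diol. C4 is set last by NaBH4 reduction of the debenzylated 2,3-trans dihydroflavonol, and the C3 hydroxyl comes from a Rubottom oxidation of a (2S)-flavanone.
- Ring C is closed by making the aryl ether bond C8a–O1: the C2 hydroxyl of an acyclic (S)-aldol adds to C8a of oxidised ring A (oxidative dearomatisation, oxa-Michael addition, re-aromatisation).
- Enabling feature: in ring A the C5 hydroxyl is para to the C8 methoxy group (a hydroquinone monomethyl ether), and C8a is the only ring carbon bearing H, between C8 and the acyl-bearing C4a. Two-electron oxidation therefore gives a p-quinone monoketal in which C8a is the β-carbon of both the C5 and the C4 carbonyl.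
- The aldol (C2–C3 bond, sets C2) comes from a catalytic enantioselective Mukaiyama aldol union of the ring A methyl ketone silyl enol ether with 3,4,5-tris(benzyloxy)benzaldehyde. The ring A ketone comes from acetosyringone by benzylation, ortho-iodination and hydroxylation.
- Ring order: rings A and B are purchased; ring C is the only ring formed (step 6).

Key step: step 6

Remark: flavonoid numbering (O1, C2, C3, C4, C4a, C5 to C8, C8a) is used for all intermediates, including the acyclic ones; 3,4,5-tris(benzyloxy)benzaldehyde is taken as purchasable.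
Remark: in step 5 the antipode of the bisphosphoramide catalyst that directs attack to the Si face of the aldehyde is assumed; the sense is to be checked on the first run and the other antipode used if needed.

Step 1
Reactants: 1 acetosyringone, 1-(4-hydroxy-3,5-dimethoxyphenyl)ethan-1-one
Product: 2 1-[4-(benzyloxy)-3,5-dimethoxyphenyl]ethan-1-one
Conditions: BnBr, K2CO3, DMF, 60 °C
Reagents that add atoms: benzyl bromide, BrCc1ccccc1
Why: Williamson etherification of the only phenol masks the future C7 oxygen as a benzyl ether, which should survive every step up to the final hydrogenolysis and keeps this oxygen out of the later phenol oxidation.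

Step 2
Reactants: 2 1-[4-(benzyloxy)-3,5-dimethoxyphenyl]ethan-1-one
Product: 3 1-[4-(benzyloxy)-2-iodo-3,5-dimethoxyphenyl]ethan-1-one
Conditions: I2 (1.05 equiv), CF3CO2Ag, CH2Cl2, 0 °C to rt
Reagents that add atoms: iodine, II
Why: Silver-assisted electrophilic aromatic iodination can only attack the two equivalent ring positions ortho to the acetyl group, each ortho and para to a methoxy group, and one equivalent should stop at the mono-iodide without α-halogenation of the ketone.

Step 3
Reactants: 3 1-[4-(benzyloxy)-2-iodo-3,5-dimethoxyphenyl]ethan-1-one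
Product: 4 1-[4-(benzyloxy)-2-hydroxy-3,5-dimethoxyphenyl]ethan-1-one
Conditions: CuI (10 mol%), 1,10-phenanthroline (20 mol%), KOH, DMSO/H2O (1:1), 100 °C; then 1 M HCl
Reagents that add atoms: potassium hydroxide, [K+].[OH-]
Why: Ullmann-type copper-catalysed hydroxylation of an aryl iodide, assisted here by the ortho acetyl group, installs the phenol that becomes the C5 hydroxyl and the oxidation handle of ring A.

Step 4
Reactants: 4 1-[4-(benzyloxy)-2-hydroxy-3,5-dimethoxyphenyl]ethan-1-one
Product: 5 [1-[4-(benzyloxy)-3,5-dimethoxy-2-(trimethylsilyloxy)phenyl]ethenyloxy]trimethylsilane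
Conditions: TMSOTf (2.4 equiv), Et3N, CH2Cl2, 0 °C
Reagents that add atoms: trimethylsilyl trifluoromethanesulfonate, C[Si](C)(C)OS(=O)(=O)C(F)(F)F
Why: Soft enolisation silylates both the phenol and the methyl ketone and gives the silyl enol ether needed for a Mukaiyama aldol addition without a free enolate.

Step 5
Reactants: 5 [1-[4-(benzyloxy)-3,5-dimethoxy-2-(trimethylsilyloxy)phenyl]ethenyloxy]trimethylsilane; 6 3,4,5-tris(benzyloxy)benzaldehyde
Product: 8 (3S)-1-[4-(benzyloxy)-2-hydroxy-3,5-dimethoxyphenyl]-3-hydroxy-3-[3,4,5-tris(benzyloxy)phenyl]propan-1-one, via trichlorosilyl aldolate 7 (not isolated)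
Conditions: SiCl4 (1.5 equiv), chiral binaphthyl-2,2'-diamine-derived bisphosphoramide (5 mol%), iPr2NEt (10 mol%), CH2Cl2, −78 °C; then aq. KF/KH2PO4
Reagents that add atoms: none
Why: In this Lewis-base-activated SiCl4 Mukaiyama aldol addition of a methyl-ketone silyl enol ether to an aromatic aldehyde, the chiral phosphoramide-bound trichlorosilyl cation should expose the Si face of 6 and so set the (S) carbinol centre (the future C2), and the aqueous fluoride work-up frees both the carbinol and the phenol.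

Step 6
Reactants: 8 (3S)-1-[4-(benzyloxy)-2-hydroxy-3,5-dimethoxyphenyl]-3-hydroxy-3-[3,4,5-tris(benzyloxy)phenyl]propan-1-one
Product: 11 (2S)-7-(benzyloxy)-5-hydroxy-6,8-dimethoxy-2-[3,4,5-tris(benzyloxy)phenyl]-2,3-dihydro-4H-chromen-4-one, via quinone monoketal 9 (not isolated), via oxa-Michael adduct 10 (not isolated)
Conditions: PhI(OAc)2 (1.0 equiv), MeOH (5 equiv), CH2Cl2, −20 to 0 °C; then CSA (10 mol%), 0 °C to rt
Reagents that add atoms: methanol, CO (supplies one of the two C8 ketal methoxy groups of 9; one of the two is lost again on aromatisation)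
Why: Proposed new method: PhI(OAc)2 exchanges a ligand for the C5 phenol of 8 and methanol attacks the para carbon C8, which already carries OMe, to give the 2-acyl p-quinone monoketal 9; in 9 the lone ring CH (C8a) is the β-carbon of both the C5 dienone carbonyl and the C4 ketone, so the C2 hydroxyl should add to it in a favoured 6-endo-trig oxa-Michael closure of ring C to give 10, and acid-catalysed loss of methanol from the C8 ketal re-aromatises ring A to 11 with 5-OH and 8-OMe in place. The closest known reaction types are the Michael addition and aromatisation of nucleophiles on quinone monoketals (regiospecific quinone equivalents) and the oxa-Michael addition of alcohols to C3 of 2-acyl-1,4-benzoquinones; what is new is their coupling into one dehydrogenative aryl C–H etherification that builds a chromanone. No new stereocentre remains: the sp3 centre formed at C8a is erased on aromatisation, and C2 keeps its (S) configuration because its C–O bond is never broken. The step needs oxidation of ring A only (it holds the only free phenol; C7 is benzylated and ring B is fully etherified), addition at C8a by the tethered hydroxyl and not by methanol (six-membered intramolecular path, methanol limited to 5 equiv), and no second oxidation of 11 (exactly 1.0 equiv of oxidant is consumed in the cold before the acid that triggers aromatisation is added).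

Step 7
Reactants: 11 (2S)-7-(benzyloxy)-5-hydroxy-6,8-dimethoxy-2-[3,4,5-tris(benzyloxy)phenyl]-2,3-dihydro-4H-chromen-4-one
Product: 12 (2S)-7-(benzyloxy)-6,8-dimethoxy-4,5-bis(trimethylsilyloxy)-2-[3,4,5-tris(benzyloxy)phenyl]-2H-chromene
Conditions: TMSOTf (2.5 equiv), Et3N, CH2Cl2, 0 °C
Reagents that add atoms: trimethylsilyl trifluoromethanesulfonate, C[Si](C)(C)OS(=O)(=O)C(F)(F)F
Why: Soft enolisation gives the C3–C4 silyl enol ether (and the C5 silyl ether) without a free enolate, which should avoid the base-induced retro-oxa-Michael ring opening that would scramble C2.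

Step 8
Reactants: 12 (2S)-7-(benzyloxy)-6,8-dimethoxy-4,5-bis(trimethylsilyloxy)-2-[3,4,5-tris(benzyloxy)phenyl]-2H-chromene
Product: 14 (2R,3R)-7-(benzyloxy)-3,5-dihydroxy-6,8-dimethoxy-2-[3,4,5-tris(benzyloxy)phenyl]-2,3-dihydro-4H-chromen-4-one, via silyloxy epoxide 13 (not isolated)
Conditions: dimethyldioxirane (1.1 equiv, acetone solution), CH2Cl2, −40 to 0 °C; then AcOH/MeOH/H2O, rt
Reagents that add atoms: dimethyldioxirane, CC1(C)OO1
Why: In this Rubottom oxidation the dioxirane should epoxidise the enol ether on the face anti to the C2 aryl group, so that hydrolysis gives the 2,3-trans (3R) ketol, which is also the thermodynamically preferred epimer.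

Step 9
Reactants: 14 (2R,3R)-7-(benzyloxy)-3,5-dihydroxy-6,8-dimethoxy-2-[3,4,5-tris(benzyloxy)phenyl]-2,3-dihydro-4H-chromen-4-one
Product: 15 (2R,3R)-3,5,7-trihydroxy-6,8-dimethoxy-2-(3,4,5-trihydroxyphenyl)-2,3-dihydro-4H-chromen-4-one
Conditions: H2 (1 atm), Pd/C, EtOAc/MeOH, rt
Reagents that add atoms: none
Why: Neutral hydrogenolysis over palladium on carbon cleaves the four benzyl ethers while the hydrogen-bonded C4 ketone, the ring C ether and both stereocentres should stay untouched.

Step 10
Reactants: 15 (2R,3R)-3,5,7-trihydroxy-6,8-dimethoxy-2-(3,4,5-trihydroxyphenyl)-2,3-dihydro-4H-chromen-4-one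
Product: 16 (2R,3S,4R)-6,8-dimethoxy-2-(3,4,5-trihydroxyphenyl)-3,4-dihydro-2H-chromene-3,4,5,7-tetrol
Conditions: NaBH4, EtOH, 0 °C, argon; then pH 7 phosphate buffer
Reagents that add atoms: none
Why: NaBH4 reduction of a 2,3-trans dihydroflavonol delivers hydride axially to C4 and gives the equatorial 4-hydroxyl trans to the 3-hydroxyl, the classical route from dihydroflavonols to 2,3-trans-3,4-trans flavan-3,4-diols, so the (2R,3S,4R) diol should result.

**Compound list**
1 | acetosyringone, 1-(4-hydroxy-3,5-dimethoxyphenyl)ethan-1-one | CC(=O)c1cc(OC)c(O)c(OC)c1 | starting material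
2 | 1-[4-(benzyloxy)-3,5-dimethoxyphenyl]ethan-1-one | CC(=O)c1cc(OC)c(OCc2ccccc2)c(OC)c1 | intermediate
3 | 1-[4-(benzyloxy)-2-iodo-3,5-dimethoxyphenyl]ethan-1-one | CC(=O)c1cc(OC)c(OCc2ccccc2)c(OC)c1I | intermediate
4 | 1-[4-(benzyloxy)-2-hydroxy-3,5-dimethoxyphenyl]ethan-1-one | CC(=O)c1cc(OC)c(OCc2ccccc2)c(OC)c1O | intermediate
5 | [1-[4-(benzyloxy)-3,5-dimethoxy-2-(trimethylsilyloxy)phenyl]ethenyloxy]trimethylsilane | C=C(O[Si](C)(C)C)c1cc(OC)c(OCc2ccccc2)c(OC)c1O[Si](C)(C)C | intermediate
6 | 3,4,5-tris(benzyloxy)benzaldehyde | O=Cc1cc(OCc2ccccc2)c(OCc2ccccc2)c(OCc2ccccc2)c1 | starting material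
7 | (3S)-1-[4-(benzyloxy)-3,5-dimethoxy-2-(trimethylsilyloxy)phenyl]-3-(trichlorosilyloxy)-3-[3,4,5-tris(benzyloxy)phenyl]propan-1-one (not isolated) | COc1cc(C(=O)C[C@H](O[Si](Cl)(Cl)Cl)c2cc(OCc3ccccc3)c(OCc3ccccc3)c(OCc3ccccc3)c2)c(O[Si](C)(C)C)c(OC)c1OCc1ccccc1 | intermediate
8 | (3S)-1-[4-(benzyloxy)-2-hydroxy-3,5-dimethoxyphenyl]-3-hydroxy-3-[3,4,5-tris(benzyloxy)phenyl]propan-1-one | COc1cc(C(=O)C[C@H](O)c2cc(OCc3ccccc3)c(OCc3ccccc3)c(OCc3ccccc3)c2)c(O)c(OC)c1OCc1ccccc1 | intermediate
9 | 3-(benzyloxy)-6-[(3S)-3-hydroxy-3-[3,4,5-tris(benzyloxy)phenyl]propanoyl]-2,4,4-trimethoxycyclohexa-2,5-dien-1-one (not isolated) | O=C1C(C(=O)C[C@H](O)c2cc(OCc3ccccc3)c(OCc3ccccc3)c(OCc3ccccc3)c2)=CC(OC)(OC)C(OCc2ccccc2)=C1OC | intermediate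
10 | (2S)-7-(benzyloxy)-5-hydroxy-6,8,8-trimethoxy-2-[3,4,5-tris(benzyloxy)phenyl]-2,3,8,8a-tetrahydro-4H-chromen-4-one, enol form, C8a configuration not defined (not isolated) | O=C1C[C@@H](c3cc(OCc4ccccc4)c(OCc4ccccc4)c(OCc4ccccc4)c3)OC2C1=C(O)C(OC)=C(OCc1ccccc1)C2(OC)OC | intermediate
11 | (2S)-7-(benzyloxy)-5-hydroxy-6,8-dimethoxy-2-[3,4,5-tris(benzyloxy)phenyl]-2,3-dihydro-4H-chromen-4-one | COc1c(OCc3ccccc3)c(OC)c2c(c1O)C(=O)C[C@@H](c1cc(OCc3ccccc3)c(OCc3ccccc3)c(OCc3ccccc3)c1)O2 | intermediate
12 | (2S)-7-(benzyloxy)-6,8-dimethoxy-4,5-bis(trimethylsilyloxy)-2-[3,4,5-tris(benzyloxy)phenyl]-2H-chromene | COc1c(OCc3ccccc3)c(OC)c2c(c1O[Si](C)(C)C)C(O[Si](C)(C)C)=C[C@@H](c1cc(OCc3ccccc3)c(OCc3ccccc3)c(OCc3ccccc3)c1)O2 | intermediate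
13 | 3,4-epoxide of 12, oxirane oxygen on the face opposite the C2 aryl group (not isolated) | COc1c(OCc3ccccc3)c(OC)c2c(c1O[Si](C)(C)C)[C@]5(O[Si](C)(C)C)O[C@@H]5[C@@H](c1cc(OCc3ccccc3)c(OCc3ccccc3)c(OCc3ccccc3)c1)O2 | intermediate
14 | (2R,3R)-7-(benzyloxy)-3,5-dihydroxy-6,8-dimethoxy-2-[3,4,5-tris(benzyloxy)phenyl]-2,3-dihydro-4H-chromen-4-one | COc1c(OCc3ccccc3)c(OC)c2c(c1O)C(=O)[C@H](O)[C@@H](c1cc(OCc3ccccc3)c(OCc3ccccc3)c(OCc3ccccc3)c1)O2 | intermediate
15 | (2R,3R)-3,5,7-trihydroxy-6,8-dimethoxy-2-(3,4,5-trihydroxyphenyl)-2,3-dihydro-4H-chromen-4-one | COc1c(O)c(OC)c2c(c1O)C(=O)[C@H](O)[C@@H](c1cc(O)c(O)c(O)c1)O2 | intermediate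
16 | (2R,3S,4R)-6,8-dimethoxy-2-(3,4,5-trihydroxyphenyl)-3,4-dihydro-2H-chromene-3,4,5,7-tetrol | COc1c(O)c(OC)c2c(c1O)[C@@H](O)[C@H](O)[C@@H](c1cc(O)c(O)c(O)c1)O2 | target

**Totals**
Total step count: 10. Longest linear sequence: 10 steps (from 1 to 16; aldehyde 6 enters in step 5).

**Steps most likely to fail**

Step 6 (proposed new method). What may go wrong: a second oxidation of the cyclised phenol by oxidant still present; capture of the monoketal at C8a by methanol or water in place of the side-chain hydroxyl; acid-induced ionisation at the benzylic C2 during aromatisation, with loss of configuration. The fallback uses known chemistry, sets out from 8 and returns at 11. Oxidative demethylation of the p-methoxyphenol 8 with PhI(OAc)2 in aqueous MeCN gives the 2-acyl-1,4-benzoquinone F1. The side-chain hydroxyl adds to C3 of the acylquinone (oxa-Michael addition, then tautomerisation), and a Na2S2O4 wash returns any quinone-level material, to give the 5,8-dihydroxychromanone F2. Over-oxidation is harmless at this oxidation level. Hydrogen bonding of the 5-hydroxyl to the C4 carbonyl leaves only the 8-hydroxyl for methylation with Me3SiCHN2 in MeOH/toluene, which gives 11.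

Step 5. What may go wrong: low enantioselectivity or low conversion because the enol ether is ortho-substituted and very electron-rich, or exchange of the aryl silyl ether with SiCl4. The fallback sets out from 4 and returns at 8. Allylation (allyl bromide, K2CO3, DMF) gives the allyl ether F3. Claisen–Schmidt condensation with 6 (KOH, EtOH) gives the (E)-chalcone F4. Copper-catalysed enantioselective conjugate borylation (CuCl, NaOtBu, a Josiphos ligand of the antipode that gives the (S) product, B2pin2, MeOH, THF) gives the β-boryl ketone F5. Oxidation with NaBO3·4H2O, with retention, gives the (S)-β-hydroxy ketone F6. Deallylation with Pd(PPh3)4 and morpholine under neutral conditions gives 8.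

Step 8. What may go wrong: poor facial selectivity of the epoxidation, oxidation of the electron-rich ring A by the dioxirane, or partial ring opening during enol silylation in step 7 that erodes C2.

Further compounds
F1 | step 6 | 2-(benzyloxy)-5-[(3S)-3-hydroxy-3-[3,4,5-tris(benzyloxy)phenyl]propanoyl]-3-methoxycyclohexa-2,5-diene-1,4-dione | O=C1C(C(=O)C[C@H](O)c2cc(OCc3ccccc3)c(OCc3ccccc3)c(OCc3ccccc3)c2)=CC(=O)C(OCc2ccccc2)=C1OC
F2 | step 6 | (2S)-7-(benzyloxy)-5,8-dihydroxy-6-methoxy-2-[3,4,5-tris(benzyloxy)phenyl]-2,3-dihydro-4H-chromen-4-one | COc1c(OCc3ccccc3)c(O)c2c(c1O)C(=O)C[C@@H](c1cc(OCc3ccccc3)c(OCc3ccccc3)c(OCc3ccccc3)c1)O2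
F3 | step 5 | 1-[2-(allyloxy)-4-(benzyloxy)-3,5-dimethoxyphenyl]ethan-1-one | CC(=O)c1cc(OC)c(OCc2ccccc2)c(OC)c1OCC=C
F4 | step 5 | (E)-1-[2-(allyloxy)-4-(benzyloxy)-3,5-dimethoxyphenyl]-3-[3,4,5-tris(benzyloxy)phenyl]prop-2-en-1-one | COc1cc(C(=O)/C=C/c2cc(OCc3ccccc3)c(OCc3ccccc3)c(OCc3ccccc3)c2)c(OCC=C)c(OC)c1OCc1ccccc1
F5 | step 5 | (3S)-1-[2-(allyloxy)-4-(benzyloxy)-3,5-dimethoxyphenyl]-3-(4,4,5,5-tetramethyl-1,3,2-dioxaborolan-2-yl)-3-[3,4,5-tris(benzyloxy)phenyl]propan-1-one | COc1cc(C(=O)C[C@H](B2OC(C)(C)C(C)(C)O2)c2cc(OCc3ccccc3)c(OCc3ccccc3)c(OCc3ccccc3)c2)c(OCC=C)c(OC)c1OCc1ccccc1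
F6 | step 5 | (3S)-1-[2-(allyloxy)-4-(benzyloxy)-3,5-dimethoxyphenyl]-3-hydroxy-3-[3,4,5-tris(benzyloxy)phenyl]propan-1-one | COc1cc(C(=O)C[C@H](O)c2cc(OCc3ccccc3)c(OCc3ccccc3)c(OCc3ccccc3)c2)c(OCC=C)c(OC)c1OCc1ccccc1
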